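Readings and results come from a simulation for an exercise, and the scatter is random.

**The trap.** Early samples mislead: at 0.333 h the south-west run reads 0.5 % target against 0.1 % other capture product, which looks like a lead for the target but lies inside the scatter.

| flask | starting material | first nucleophile | second nucleophile | remark | time |
|---|---|---|---|---|---|
| east | 0.050 M | 0.030 M | 0.10 M | run made earlier |  |
| south-west | 0.050 M | 0.045 M | 0.10 M | run made earlier |  |
| flask | 0.050 M | 0.0600 M | 0.100 M |  | 8.0 h |

- east (time / h: other capture product / %, target / %): 1.00: 8.9, 1.3; 2.00: 24.3, 1.4; 3.00: 37.2, 0.4; 4.00: 46.8, 0.3; 5.00: 54.3, 0.4; 6.00: 63.8, 2.6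
- south-west (time / h: other capture product / %, target / %): 0.333: 0.1, 0.5; 1.00: 9.3, 2.1; 2.00: 22.1, 3.8; 3.00: 36.2, 2.6; 4.00: 46.6, 2.3; 5.00: 56.1, 2.6; 6.00: 63.2, 2.4

(standard deviation of a reading: 1 percentage point)

- the analysis behind the earlier runs scatters by 1 percentage point, standard deviation

- share of other capture product in other capture product plus target at 20 min
- share of other capture product in other capture product plus target at 80 min
- share of other capture product in other capture product plus target at 8.0 h
- which of other capture product and target there is more of at 8.0 h

**My ratio.** I divide one product's reading by the other's at the same hour and treat the result as a value for that hour: the south-west odds of target over other capture product fall from 0.226 at 1.00 h to 0.0380 at 6.00 h. I take the odds of target over other capture product at 1.00 h and divide them by the charge ratio c(first nucleophile)/c(second nucleophile). The east run gives 0.487 and the south-west run 0.502, both rough readings. Their mean, 0.494, is my capture ratio S, a reading for that hour.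

**Turned round.** The target leads once the odds pass one. In this flask S times the charge ratio gives 0.297 at that hour, short by a factor of 3.37. The gap then widens: the south-west odds read 0.0380 at 6.00 h, a factor of 26.3 short, while this flask's charge ratio is 1.33 times the south-west one. I commit to the other capture product at 8.0 h.

**The forecast.** It gives shares of 25 %, 77 % and 94 %, with the other capture product ahead, and for the target its extrapolation “gives a plateau of about 4–5% at 0.060 M”.

**The flask.** The shares come out at 63.7 %, 84.0 % and 98.1 %, and at 8.0 h the flask holds 73.5 % other capture product against 1.39 % target.

    second nucleophile + intermediate → other capture product (k = 20.2 L mol⁻¹ h⁻¹)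
    first nucleophile + intermediate ⇌ target (K = 6.54 L mol⁻¹, k = 33.3 L mol⁻¹ h⁻¹)
    starting material + target → side product (k = 3.91 L mol⁻¹ h⁻¹)
    first nucleophile → decomposition product (k = 2.17 × 10⁻⁴ h⁻¹)
    starting material → intermediate (k = 0.208 h⁻¹)

**What to watch.** The target in this flask peaks at 2.80 % near 2.03 h, then sinks. At 80 min the flask's odds are 0.191, so its S stands at 0.318, against 0.494 read at 1.00 h. Applied to the neighbour flask with 0.024 M first nucleophile, that value gives odds of 0.0764, a share of 92.9 %; the neighbour stands at 93.0 %.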